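- The amounts in the two earlier runs did not add up. At 15.0 min the feed had put in 75.0% of the charge, yet free substrate read 61.7% in eta and 59.5% in beta, so it was draining away as it came in.

| setting | eta | beta | north-west | south-west | west |
|---|---|---|---|---|---|
| substrate | 1 M (fed, over 20 min) | 1 M (fed, over 20 min) | 1.0 M (fed, over 20 min) | 1.0 M (fed, over 20 min) | 1.0 M (fed, over 20 min) |
| reagent in the second phase | 0.98 equiv | 2 equiv | 1.10 equiv | 1.70 equiv | 2.50 equiv |
| remark | run made earlier; the fed solution adds 0.25 times the starting volume | run made earlier; the fed solution adds 0.25 times the starting volume | the fed solution adds 0.25 times the starting volume | the fed solution adds 0.25 times the starting volume | the fed solution adds 0.25 times the starting volume |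
| time |  |  | 30 min | 30 min | 30 min |
| volume of the second phase over the first |  |  | 2.0 | 2.0 | 2.0 |

- eta (time / min: substrate / %, over-reacted product / %, target / %): 0.833: 3.6, 0.1, 0; 2.50: 12.3, 0, 0.1; 4.00: 18.7, 0, 0; 6.00: 27.2, 0, 0; 10.0: 44.6, 0, 0.6; 12.0: 51.0, 0.3, 2.1; 15.0: 61.7, 0, 2.6
- beta (time / min: substrate / %, over-reacted product / %, target / %): 0.833: 4.5, 0.5, 0; 2.50: 12.0, 0, 0; 4.00: 19.1, 0, 0; 6.00: 27.9, 0.1, 0.3; 10.0: 43.0, 1.0, 2.0; 12.0: 49.5, 0.5, 3.0; 15.0: 59.5, 1.4, 4.6

(each reading ± 0.3 percentage points)

- charges are per starting volume, the dose included; the dosed solution carries all of it
- in the second phase: reagent in the second phase; everything else is in the first
- charges count per volume of the first phase; a concentration in a rate is the amount of a species over the volume of its own phase; every rate counts per litre of the first phase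
- the earlier runs hold the two phases in the same ratio of volumes as the flask asked about
- percentages count the whole charge, also what has not yet gone in
- a reading of substrate is of its free form alone

* which of these there is most of at the end, counted by the substrate in it, north-west (over-reacted product / target / substrate)
* which of these there is most of at the end, counted by the substrate in it, south-west (over-reacted product / target / substrate)
* which of these there is most of at the end, counted by the substrate in it, west (over-reacted product / target / substrate)
* final amount of the leader among these, as a percentage of the substrate charged, in north-west
* final amount of the leader among these, as a percentage of the substrate charged, in south-west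
* final amount of the leader among these, as a percentage of the substrate charged, in west

- You asked for a quick number and guessed that target would top west. I reckoned with one quantity, the drain constant λ: the share of free substrate leaving per minute, a pseudo-first-order constant for a given reagent charge.
- I took λ as the amount dosed but no longer free, divided by the area under the free-substrate curve. That curve rose almost straight, so I took the area as 0.5 times reading times time.
- This gave 0.0287 /min for eta and 0.0347 /min for beta, higher with more reagent.
- A straight line through both, against equivalents, met zero reagent at 0.0230 /min. So on that line part of the drain did not follow the reagent.
- The line gave 0.0294 /min for north-west, 0.0377 /min for west, beyond the equivalents tried, and 0.0330 /min for south-west, its share of free substrate leaving per minute.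
- Letting each minute take that share, during the feed and after it, I expected free substrate at 30 min of 56.3% in north-west, 52.7% in south-west and 48.2% in west.
- In west, the reagent's part of λ came to about 20.2% of the charge for target and over-reacted product together, less than the free substrate. So I put substrate first in west, not target.
- The forecast also put substrate first, but higher than I did, at 66%, 61% and 56%, saying “Free substrate therefore leads in all three flasks”.

    reagent in the reaction phase ⇌ reagent in the second phase, rate k1*([reagent in the reaction phase] - [reagent in the second phase]/K1) per volume of the first phase (partition coefficient = 2.75, kL = 0.0537 /min)
    substrate + reagent in the reaction phase → target (k = 0.123 /M/min)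
    reagent in the reaction phase + target → over-reacted product (k = 0.544 /M/min)
    substrate → decomposition product (k = 4.70 × 10⁻⁵ /min)
    substrate ⇌ dormant form (K = 13.9, k = 0.0202 /min)

- The flasks gave substrate first at 58.4% in north-west, substrate at 54.1% in south-west and substrate at 49.1% in west. At 30.0 min in south-west, the forward step from substrate to dormant form used substrate 1.8 times as fast as the step to target. That flask then held 28.9% dormant form against 9.82% target. Carried on with 0.0330 /min, my reckoning for south-west left until 50 min gave 27.2% free substrate, and that flask holds 29.8%.

The runs stem from a simulated flask with constants of no real substance; noise was put on by code.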